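**Strategy.** Ring locants follow the 7‑oxabicyclo[4.1.0]heptane core of the target: C1 (C–CH3, epoxide), C2 and C3 (CH–O‑angeloyl), C4 (CH carrying the side chain), C5 (CH2), C6 (epoxide CH). The ring is cut at C4–C5 and C1–C2 into two three‑carbon units: C1(CH3)–C6(O)–C5H2 is a latent 3‑oxopentanoate, C2–C3–C4 a β‑substituted enal. An amine‑catalysed Michael addition/aldol condensation joins them in one flask, sets C4 and gives a 5‑substituted 2‑methylcyclohex‑2‑enone. A Wharton transposition then moves the oxygen from C6 to C2; C3, C2, the epoxide and the side‑chain carbinol follow by substrate or catalyst control.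

Key step: step 3

Remark on locants: C1–C6 in the text always mean the ring positions of the target as defined above, also in intermediates.
Remark on the chemistry (assumption): the facial senses of the (R)‑diarylprolinol silyl ether (step 3) and of the (S)‑BINOL/Ti(OiPr)4 catalyst (step 15) are assigned from the accepted models for these catalysts; if the opposite sense were found, the mirror‑image catalyst would be used.

**Step 1**
Reactants: 1 but‑3‑en‑1‑ol
Product: 2 tert‑butyl(but‑3‑en‑1‑yloxy)diphenylsilane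
Conditions: TBDPSCl, imidazole, DMF, 0 °C to rt
Reagents that add atoms: tert‑butyl(chloro)diphenylsilane, CC(C)(C)[Si](Cl)(c1ccccc1)c1ccccc1
Why: Silylation of the primary alcohol (silyl ether formation); the tert‑butyldiphenylsilyl group is chosen because it should survive the hot acid of step 3 and the aqueous base of step 4.

**Step 2**
Reactants: 2 tert‑butyl(but‑3‑en‑1‑yloxy)diphenylsilane; 3 (E)‑but‑2‑enal
Product: 4 (E)‑5‑[(tert‑butyldiphenylsilyl)oxy]pent‑2‑enal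
Conditions: 3 (5 equiv), second‑generation Hoveyda–Grubbs catalyst RuCl2(=CH‑C6H4‑2‑OiPr)(H2IMes) (3 mol%), CH2Cl2, 40 °C
Reagents that add atoms: none
Why: Olefin cross‑metathesis of a terminal alkene with an excess of an electron‑poor partner should give the (E)‑enal under thermodynamic control, with loss of propene.

**Step 3**
Reactants: 4 (E)‑5‑[(tert‑butyldiphenylsilyl)oxy]pent‑2‑enal; 5 tert‑butyl 3‑oxopentanoate
Product: 7 (5R)‑5‑[2‑(tert‑butyldiphenylsilyloxy)ethyl]‑2‑methylcyclohex‑2‑en‑1‑one, via Michael adduct 6 (not isolated)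
Conditions: (R)‑2‑{bis[3,5‑bis(trifluoromethyl)phenyl](trimethylsilyloxy)methyl}pyrrolidine (10 mol%), toluene, rt; then TsOH·H2O (20 mol%), toluene, 80 °C
Reagents that add atoms: none
Why: The (R)‑diarylprolinol silyl ether turns 4 into an (E)‑iminium ion whose Re face is shielded, so the doubly activated carbon of 5 (future C5) adds to the β‑carbon (future C4) from the Si face and gives 6; TsOH then cleaves the tert‑butyl ester, the β‑keto acid loses CO2 and the ethyl‑ketone carbon (future C1) condenses with the aldehyde carbon (future C2). The closest known reaction type is the organocatalytic Michael addition of β‑keto esters to enals followed by acid‑induced aldol condensation to 5‑substituted cyclohex‑2‑enones, an asymmetric [3+3] Robinson‑type annulation. The ring closes by a 6‑(enolendo)‑exo‑trig aldol addition followed by dehydration; closure through C5 would need a four‑membered ring and should not compete. The only new stereocentre, C4, is set by the catalyst in the intermolecular step and is not enolisable afterwards. The step needs C‑alkylation at the ester‑bearing carbon, secured by its acidity, and survival of the silyl ether in hot acid, secured by the tert‑butyldiphenylsilyl group.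

**Step 4**
Reactants: 7 (5R)‑5‑[2‑(tert‑butyldiphenylsilyloxy)ethyl]‑2‑methylcyclohex‑2‑en‑1‑one
Product: 8 (1S,4S,6S)‑4‑[2‑(tert‑butyldiphenylsilyloxy)ethyl]‑1‑methyl‑7‑oxabicyclo[4.1.0]heptan‑2‑one (epoxide trans to the side chain)
Conditions: 30% H2O2, NaOH (aq.), MeOH, 0 °C
Reagents that add atoms: hydrogen peroxide, OO
Why: Weitz–Scheffer nucleophilic epoxidation of the enone; hydroperoxide should add to C2 anti to the C4 substituent and give the trans‑epoxide, whose configuration is erased in step 6 and is therefore not critical.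

**Step 5**
Reactants: 8 (1S,4S,6S)‑4‑[2‑(tert‑butyldiphenylsilyloxy)ethyl]‑1‑methyl‑7‑oxabicyclo[4.1.0]heptan‑2‑one
Product: 10 (1S,5S)‑5‑[2‑(tert‑butyldiphenylsilyloxy)ethyl]‑2‑methylcyclohex‑2‑en‑1‑ol (hydroxyl trans to the side chain), via epoxy hydrazone 9 (not isolated)
Conditions: N2H4·H2O (3 equiv), AcOH (cat.), MeOH, 0 °C to rt
Reagents that add atoms: none
Why: Wharton transposition: the epoxy hydrazone fragments with loss of N2 to the allylic alcohol, which moves the ring oxygen from C6 to C2 and the double bond to C1=C6 with retention at C2.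

**Step 6**
Reactants: 10 (1S,5S)‑5‑[2‑(tert‑butyldiphenylsilyloxy)ethyl]‑2‑methylcyclohex‑2‑en‑1‑ol
Product: 11 (5S)‑5‑[2‑(tert‑butyldiphenylsilyloxy)ethyl]‑2‑methylcyclohex‑2‑en‑1‑one
Conditions: Dess–Martin periodinane, NaHCO3, CH2Cl2, rt
Reagents that add atoms: none
Why: Dess–Martin oxidation of the secondary allylic alcohol to the conjugated enone (carbonyl now at C2); C4 is β to the carbonyl and cannot epimerise.

**Step 7**
Reactants: 11 (5S)‑5‑[2‑(tert‑butyldiphenylsilyloxy)ethyl]‑2‑methylcyclohex‑2‑en‑1‑one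
Product: 13 (5S,6S)‑6‑bromo‑5‑[2‑(tert‑butyldiphenylsilyloxy)ethyl]‑2‑methylcyclohex‑2‑en‑1‑one (bromine trans to the side chain), via silyl dienol ether 12 (not isolated)
Conditions: LDA, THF, −78 °C; TMSCl; then NBS, THF, −78 to 0 °C
Reagents that add atoms: N‑bromosuccinimide, O=C1CCC(=O)N1Br
Why: Kinetic deprotonation occurs at the α′‑methylene (C3), and bromination of the cross‑conjugated silyl enol ether should take place anti to the neighbouring C4 substituent (steric control, as in alkylations of carvone enolates), giving the trans‑α′‑bromo enone.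

**Step 8**
Reactants: 13 (5S,6S)‑6‑bromo‑5‑[2‑(tert‑butyldiphenylsilyloxy)ethyl]‑2‑methylcyclohex‑2‑en‑1‑one; 14 angelic acid [(Z)‑2‑methylbut‑2‑enoic acid]
Product: 15 (1R,6S)‑6‑[2‑(tert‑butyldiphenylsilyloxy)ethyl]‑3‑methyl‑2‑oxocyclohex‑3‑en‑1‑yl (2Z)‑2‑methylbut‑2‑enoate (ester cis to the side chain)
Conditions: 14, Cs2CO3, DMF, 0 °C to rt
Reagents that add atoms: none
Why: SN2 displacement of the carbonyl‑activated secondary bromide by cesium angelate proceeds with inversion, so the C3 oxygen ends cis to the C4 side chain; E2 elimination is disfavoured because C4–H and the bromine are cis and cannot become anti‑periplanar.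

**Step 9**
Reactants: 15 (1R,6S)‑6‑[2‑(tert‑butyldiphenylsilyloxy)ethyl]‑3‑methyl‑2‑oxocyclohex‑3‑en‑1‑yl (2Z)‑2‑methylbut‑2‑enoate
Product: 16 (1R,2S,6S)‑6‑[2‑(tert‑butyldiphenylsilyloxy)ethyl]‑2‑hydroxy‑3‑methylcyclohex‑3‑en‑1‑yl (2Z)‑2‑methylbut‑2‑enoate (all‑cis)
Conditions: NaBH4, CeCl3·7H2O, MeOH, −78 °C
Reagents that add atoms: none
Why: Luche 1,2‑reduction: hydride should attack C2 axially and anti to the pseudo‑axial C3 acyloxy group (polar Felkin–Anh), placing the new hydroxyl cis to both neighbours; a 1,2‑acyl shift between the cis oxygens would be harmless because both end as angelates.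

**Step 10**
Reactants: 16 (1R,2S,6S)‑6‑[2‑(tert‑butyldiphenylsilyloxy)ethyl]‑2‑hydroxy‑3‑methylcyclohex‑3‑en‑1‑yl (2Z)‑2‑methylbut‑2‑enoate
Product: 17 all‑cis epoxy alcohol [(2Z)‑2‑methylbut‑2‑enoate at O3 of 4‑[2‑(tert‑butyldiphenylsilyloxy)ethyl]‑1‑methyl‑7‑oxabicyclo[4.1.0]heptane‑2,3‑diol; epoxide oxygen and the substituents at C2 to C4 on one face]
Conditions: VO(acac)2 (5 mol%), tBuOOH (decane), CH2Cl2, 0 °C to rt
Reagents that add atoms: tert‑butyl hydroperoxide, CC(C)(C)OO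
Why: Hydroxyl‑directed epoxidation (VO(acac)2/tBuOOH): the vanadate ester of the allylic C2 hydroxyl delivers oxygen to the same face of the C1=C6 double bond, and the electron‑poor angelate alkene should not react.

**Step 11**
Reactants: 17 all‑cis epoxy alcohol; 14 angelic acid
Product: 18 (1S,2R,3R,4R,6S)‑4‑[2‑(tert‑butyldiphenylsilyloxy)ethyl]‑1‑methyl‑7‑oxabicyclo[4.1.0]heptane‑2,3‑diyl bis[(2Z)‑2‑methylbut‑2‑enoate]
Conditions: 14, 2,4,6‑trichlorobenzoyl chloride, Et3N, toluene, rt; then 17, toluene, 75 °C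
Reagents that add atoms: none
Why: Yamaguchi esterification through the mixed anhydride, run without a nucleophilic catalyst so that the (Z)‑angelate should not isomerise to the tiglate; no stereocentre is touched.

**Step 12**
Reactants: 18 bis‑angelate silyl ether
Product: 19 (1S,2R,3R,4R,6S)‑4‑(2‑hydroxyethyl)‑1‑methyl‑7‑oxabicyclo[4.1.0]heptane‑2,3‑diyl bis[(2Z)‑2‑methylbut‑2‑enoate]
Conditions: TBAF, AcOH, THF, 0 °C to rt
Reagents that add atoms: none
Why: Fluoride‑mediated desilylation; buffering with acetic acid should suppress acyl migration and epoxide opening.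

**Step 13**
Reactants: 19 primary alcohol
Product: 20 (1S,2R,3R,4S,6S)‑1‑methyl‑4‑(2‑oxoethyl)‑7‑oxabicyclo[4.1.0]heptane‑2,3‑diyl bis[(2Z)‑2‑methylbut‑2‑enoate]
Conditions: Dess–Martin periodinane, NaHCO3, CH2Cl2, rt
Reagents that add atoms: none
Why: Dess–Martin oxidation under buffered, near‑neutral conditions, which the epoxide and the esters should tolerate.

**Step 14**
Reactants: 20 aldehyde
Product: 22 (1S,2R,3R,4S,6S)‑1‑methyl‑4‑(3‑oxoprop‑1‑en‑2‑yl)‑7‑oxabicyclo[4.1.0]heptane‑2,3‑diyl bis[(2Z)‑2‑methylbut‑2‑enoate], via Mannich base 21 (not isolated)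
Conditions: CH2=NMe2+ I− (Eschenmoser's salt), Et3N, CH2Cl2, rt
Reagents that add atoms: N,N‑dimethylmethyleneiminium iodide, C=[N+](C)C.[I-]
Why: α‑Methylenation of the aldehyde by Mannich reaction and E1cB loss of dimethylamine creates the 1,1‑disubstituted alkene; C4 is then γ to the enal and should not be deprotonated by triethylamine.

**Step 15**
Reactants: 22 α‑methylene aldehyde
Product: 23 (1S,2R,3R,4S,6S)‑4‑[(3S)‑3‑hydroxyhexa‑1,5‑dien‑2‑yl]‑1‑methyl‑7‑oxabicyclo[4.1.0]heptane‑2,3‑diyl bis[(2Z)‑2‑methylbut‑2‑enoate]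
Conditions: (S)‑BINOL (20 mol%), Ti(OiPr)4 (10 mol%), 4 Å molecular sieves, allylSnBu3, CH2Cl2, −20 °C
Reagents that add atoms: allyltributylstannane, C=CC[Sn](CCCC)(CCCC)CCCC
Why: Keck asymmetric allylation: the BINOL–titanium catalyst should direct the allyl group to the Si face of the aldehyde and give the (S)‑carbinol by catalyst control, the ring stereocentres being too remote to interfere.

**Step 16**
Reactants: 23 homoallylic alcohol
Product: 24 (1S,2R,3R,4S,6S)‑4‑[(3S)‑3‑acetoxyhexa‑1,5‑dien‑2‑yl]‑1‑methyl‑7‑oxabicyclo[4.1.0]heptane‑2,3‑diyl bis[(2Z)‑2‑methylbut‑2‑enoate]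
Conditions: Ac2O, pyridine, DMAP (cat.), CH2Cl2, 0 °C to rt
Reagents that add atoms: acetic anhydride, CC(=O)OC(C)=O
Why: Acetylation of the secondary allylic alcohol with retention of configuration.

**Step 17**
Reactants: 24 acetate
Product: 25 (1S,2R,3R,4S,6S)‑4‑[(3S)‑3‑acetoxy‑6‑methylhepta‑1,5‑dien‑2‑yl]‑1‑methyl‑7‑oxabicyclo[4.1.0]heptane‑2,3‑diyl bis[(2Z)‑2‑methylbut‑2‑enoate] (target)
Conditions: 2‑methylbut‑2‑ene (large excess), second‑generation Grubbs catalyst RuCl2(=CHPh)(PCy3)(H2IMes) (5 mol%), CH2Cl2, 40 °C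
Reagents that add atoms: 2‑methylbut‑2‑ene, CC=C(C)C
Why: Cross‑metathesis of the monosubstituted alkene with 2‑methylbut‑2‑ene installs the prenyl terminus with loss of propene; the 1,1‑disubstituted alkene and the trisubstituted angelate alkenes are too hindered or electron‑poor to react.

**Compound list**

1 | but‑3‑en‑1‑ol | C=CCCO | starting material
2 | tert‑butyl(but‑3‑en‑1‑yloxy)diphenylsilane | C=CCCO[Si](c1ccccc1)(c1ccccc1)C(C)(C)C | intermediate
3 | (E)‑but‑2‑enal | C/C=C/C=O | starting material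
4 | (E)‑5‑[(tert‑butyldiphenylsilyl)oxy]pent‑2‑enal | O=C/C=C/CCO[Si](c1ccccc1)(c1ccccc1)C(C)(C)C | intermediate
5 | tert‑butyl 3‑oxopentanoate | CCC(=O)CC(=O)OC(C)(C)C | starting material
6 | Michael adduct, tert‑butyl (3S)‑3‑[2‑(tert‑butyldiphenylsilyloxy)ethyl]‑5‑oxo‑2‑propanoylpentanoate (mixture at C2) | CCC(=O)C(C(=O)OC(C)(C)C)[C@H](CC=O)CCO[Si](c1ccccc1)(c1ccccc1)C(C)(C)C | intermediate
7 | (5R)‑5‑[2‑(tert‑butyldiphenylsilyloxy)ethyl]‑2‑methylcyclohex‑2‑en‑1‑one | CC(C)(C)[Si](c1ccccc1)(c1ccccc1)OCC[C@@H]1CC(=O)C(C)=CC1 | intermediate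
8 | (1S,4S,6S)‑4‑[2‑(tert‑butyldiphenylsilyloxy)ethyl]‑1‑methyl‑7‑oxabicyclo[4.1.0]heptan‑2‑one | CC(C)(C)[Si](c1ccccc1)(c1ccccc1)OCC[C@@H]1CC(=O)[C@@]2(C)O[C@H]2C1 | intermediate
9 | hydrazone of 8 | CC(C)(C)[Si](c1ccccc1)(c1ccccc1)OCC[C@@H]1CC(=NN)[C@@]2(C)O[C@H]2C1 | intermediate
10 | (1S,5S)‑5‑[2‑(tert‑butyldiphenylsilyloxy)ethyl]‑2‑methylcyclohex‑2‑en‑1‑ol | CC(C)(C)[Si](c1ccccc1)(c1ccccc1)OCC[C@@H]1CC=C(C)[C@@H](O)C1 | intermediate
11 | (5S)‑5‑[2‑(tert‑butyldiphenylsilyloxy)ethyl]‑2‑methylcyclohex‑2‑en‑1‑one | CC(C)(C)[Si](c1ccccc1)(c1ccccc1)OCC[C@@H]1CC=C(C)C(=O)C1 | intermediate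
12 | tert‑butyl{2‑[(1S)‑4‑methyl‑3‑(trimethylsilyloxy)cyclohexa‑2,4‑dien‑1‑yl]ethoxy}diphenylsilane | CC(C)(C)[Si](c1ccccc1)(c1ccccc1)OCC[C@@H]1CC=C(C)C(O[Si](C)(C)C)=C1 | intermediate
13 | (5S,6S)‑6‑bromo‑5‑[2‑(tert‑butyldiphenylsilyloxy)ethyl]‑2‑methylcyclohex‑2‑en‑1‑one | CC(C)(C)[Si](c1ccccc1)(c1ccccc1)OCC[C@@H]1CC=C(C)C(=O)[C@H]1Br | intermediate
14 | angelic acid, (Z)‑2‑methylbut‑2‑enoic acid | C/C=C(/C)C(=O)O | starting material
15 | (1R,6S)‑6‑[2‑(tert‑butyldiphenylsilyloxy)ethyl]‑3‑methyl‑2‑oxocyclohex‑3‑en‑1‑yl (2Z)‑2‑methylbut‑2‑enoate | CC(C)(C)[Si](c1ccccc1)(c1ccccc1)OCC[C@@H]1CC=C(C)C(=O)[C@@H]1OC(=O)/C(C)=C\C | intermediate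
16 | (1R,2S,6S)‑6‑[2‑(tert‑butyldiphenylsilyloxy)ethyl]‑2‑hydroxy‑3‑methylcyclohex‑3‑en‑1‑yl (2Z)‑2‑methylbut‑2‑enoate | CC(C)(C)[Si](c1ccccc1)(c1ccccc1)OCC[C@@H]1CC=C(C)[C@H](O)[C@@H]1OC(=O)/C(C)=C\C | intermediate
17 | all‑cis epoxy alcohol: (2Z)‑2‑methylbut‑2‑enoate at O3 of 4‑[2‑(tert‑butyldiphenylsilyloxy)ethyl]‑1‑methyl‑7‑oxabicyclo[4.1.0]heptane‑2,3‑diol | CC(C)(C)[Si](c1ccccc1)(c1ccccc1)OCC[C@@H]1C[C@@H]2O[C@]2(C)[C@H](O)[C@@H]1OC(=O)/C(C)=C\C | intermediate
18 | (1S,2R,3R,4R,6S)‑4‑[2‑(tert‑butyldiphenylsilyloxy)ethyl]‑1‑methyl‑7‑oxabicyclo[4.1.0]heptane‑2,3‑diyl bis[(2Z)‑2‑methylbut‑2‑enoate] | CC(C)(C)[Si](c1ccccc1)(c1ccccc1)OCC[C@@H]1C[C@@H]2O[C@]2(C)[C@H](OC(=O)/C(C)=C\C)[C@@H]1OC(=O)/C(C)=C\C | intermediate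
19 | (1S,2R,3R,4R,6S)‑4‑(2‑hydroxyethyl)‑1‑methyl‑7‑oxabicyclo[4.1.0]heptane‑2,3‑diyl bis[(2Z)‑2‑methylbut‑2‑enoate] | OCC[C@@H]1C[C@@H]2O[C@]2(C)[C@H](OC(=O)/C(C)=C\C)[C@@H]1OC(=O)/C(C)=C\C | intermediate
20 | (1S,2R,3R,4S,6S)‑1‑methyl‑4‑(2‑oxoethyl)‑7‑oxabicyclo[4.1.0]heptane‑2,3‑diyl bis[(2Z)‑2‑methylbut‑2‑enoate] | O=CC[C@@H]1C[C@@H]2O[C@]2(C)[C@H](OC(=O)/C(C)=C\C)[C@@H]1OC(=O)/C(C)=C\C | intermediate
21 | Mannich base of 20 (2‑[(dimethylamino)methyl] aldehyde, mixture at the new centre) | CN(C)CC(C=O)[C@@H]1C[C@@H]2O[C@]2(C)[C@H](OC(=O)/C(C)=C\C)[C@@H]1OC(=O)/C(C)=C\C | intermediate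
22 | (1S,2R,3R,4S,6S)‑1‑methyl‑4‑(3‑oxoprop‑1‑en‑2‑yl)‑7‑oxabicyclo[4.1.0]heptane‑2,3‑diyl bis[(2Z)‑2‑methylbut‑2‑enoate] | C=C(C=O)[C@@H]1C[C@@H]2O[C@]2(C)[C@H](OC(=O)/C(C)=C\C)[C@@H]1OC(=O)/C(C)=C\C | intermediate
23 | (1S,2R,3R,4S,6S)‑4‑[(3S)‑3‑hydroxyhexa‑1,5‑dien‑2‑yl]‑1‑methyl‑7‑oxabicyclo[4.1.0]heptane‑2,3‑diyl bis[(2Z)‑2‑methylbut‑2‑enoate] | C=C([C@H](CC=C)O)[C@@H]1C[C@@H]2O[C@]2(C)[C@H](OC(=O)/C(C)=C\C)[C@@H]1OC(=O)/C(C)=C\C | intermediate
24 | (1S,2R,3R,4S,6S)‑4‑[(3S)‑3‑acetoxyhexa‑1,5‑dien‑2‑yl]‑1‑methyl‑7‑oxabicyclo[4.1.0]heptane‑2,3‑diyl bis[(2Z)‑2‑methylbut‑2‑enoate] | C=C([C@H](CC=C)OC(C)=O)[C@@H]1C[C@@H]2O[C@]2(C)[C@H](OC(=O)/C(C)=C\C)[C@@H]1OC(=O)/C(C)=C\C | intermediate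
25 | (1S,2R,3R,4S,6S)‑4‑[(3S)‑3‑acetoxy‑6‑methylhepta‑1,5‑dien‑2‑yl]‑1‑methyl‑7‑oxabicyclo[4.1.0]heptane‑2,3‑diyl bis[(2Z)‑2‑methylbut‑2‑enoate] | C=C([C@H](CC=C(C)C)OC(C)=O)[C@@H]1C[C@@H]2O[C@]2(C)[C@H](OC(=O)/C(C)=C\C)[C@@H]1OC(=O)/C(C)=C\C | target

**Step count.** Total: 17 steps. Longest linear sequence: 17 steps (from 1).

**Steps most likely to fail**

Step 8 (together with the bromination of step 7). The bromo ketone may epimerise by bromide exchange or enolisation before it is substituted, and substitution next to the branched C4 may be slow, so the configuration at C3 would not be cleanly inverted. The fallback sets out from 11 and comes back at 15. Ketone 11 is enolised as in step 7 to the silyl dienol ether 12, which is oxidised with mCPBA (Rubottom oxidation, oxygen entering anti to the C4 substituent) to the trans‑α′‑hydroxy enone (5S,6S)‑5‑[2‑(tert‑butyldiphenylsilyloxy)ethyl]‑6‑hydroxy‑2‑methylcyclohex‑2‑en‑1‑one F1. Mitsunobu esterification of this alcohol with angelic acid 14 (PPh3, DIAD, toluene, 0 °C) inverts C3 and should give 15.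

Step 11. Acylation of the hindered C2 hydroxyl, which lies between the epoxide carbon and the acyloxy‑bearing carbon, may be slow. Prolonged heating could then isomerise the activated angelate to the tiglate or open the epoxide with chloride. The fallback sets out from 17 and comes back at 18. Alcohol 17 is esterified with 2‑[bis(2,2,2‑trifluoroethoxy)phosphoryl]propanoic acid (DCC, DMAP, CH2Cl2) to the phosphonate ester of 17 at O2 F2. The (Z)‑enoate is then built on the molecule by Still–Gennari olefination with acetaldehyde (KHMDS, 18‑crown‑6, THF, −78 °C), which should give 18.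

Step 15. Facial selectivity at the 2‑substituted acrolein may be poor, because the Lewis‑basic esters and the epoxide can compete for the titanium catalyst; the carbinol would then form as a mixture of epimers. The fallback sets out from 22 and comes back at 23. Barbier allylation of 22 (allyl bromide, indium powder, THF/H2O) gives the epimeric carbinol mixture 4‑(3‑hydroxyhexa‑1,5‑dien‑2‑yl) bis‑angelate F3. Dess–Martin oxidation gives the α‑methylene ketone 4‑(3‑oxohexa‑1,5‑dien‑2‑yl) bis‑angelate F4. Corey–Bakshi–Shibata reduction with (R)‑2‑methyl‑CBS‑oxazaborolidine and catecholborane (toluene, −78 °C; the alkenyl group acts as the large substituent) should then return 23.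

**Further compounds**

F1 | step 8 | (5S,6S)‑5‑[2‑(tert‑butyldiphenylsilyloxy)ethyl]‑6‑hydroxy‑2‑methylcyclohex‑2‑en‑1‑one | CC(C)(C)[Si](c1ccccc1)(c1ccccc1)OCC[C@@H]1CC=C(C)C(=O)[C@H]1O
F2 | step 11 | 2‑[bis(2,2,2‑trifluoroethoxy)phosphoryl]propanoate of 17 at O2 (all‑cis ring; mixture at the phosphonate‑bearing carbon) | CC(C)(C)[Si](c1ccccc1)(c1ccccc1)OCC[C@@H]1C[C@@H]2O[C@]2(C)[C@H](OC(=O)C(C)P(=O)(OCC(F)(F)F)OCC(F)(F)F)[C@@H]1OC(=O)/C(C)=C\C
F3 | step 15 | 4‑(3‑hydroxyhexa‑1,5‑dien‑2‑yl)‑1‑methyl‑7‑oxabicyclo[4.1.0]heptane‑2,3‑diyl bis[(2Z)‑2‑methylbut‑2‑enoate], ring as in 23, mixture of carbinol epimers | C=C(C(O)CC=C)[C@@H]1C[C@@H]2O[C@]2(C)[C@H](OC(=O)/C(C)=C\C)[C@@H]1OC(=O)/C(C)=C\C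
F4 | step 15 | 1‑methyl‑4‑(3‑oxohexa‑1,5‑dien‑2‑yl)‑7‑oxabicyclo[4.1.0]heptane‑2,3‑diyl bis[(2Z)‑2‑methylbut‑2‑enoate], ring as in 23 | C=C(C(=O)CC=C)[C@@H]1C[C@@H]2O[C@]2(C)[C@H](OC(=O)/C(C)=C\C)[C@@H]1OC(=O)/C(C)=C\C
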